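## Analysis of the target

The target 26 is a bisabolane-type sesquiterpenoid triester built on one carbocycle, ring A (C1–C6), which carries the chain C7–C11 at C1. In the numbering used here C2 is the only ring CH2, C3–C4 is an epoxide with a methyl group on C4, C5 and C6 bear angelate esters, C7 carries an exocyclic methylene, C8 bears the third angelate, and C10–C11 is a trisubstituted epoxide. Ring A has five contiguous stereocentres, (1R,3S,4S,5S,6R): the C1 chain is trans to the C6 oxygen, the C6 oxygen is trans to the C5 oxygen, and the epoxide oxygen lies on the face of the C6 oxygen, anti to the C5 ester and to the C1 chain. The chain adds C8 (S) and C10 (R), which are insulated from the ring by the sp2 carbon C7 and from each other by C9, so neither can be relayed from ring A. The sensitive groups are the three (Z)-2-methylbut-2-enoates (they isomerise to tiglates under nucleophilic catalysis or excess strong base), the two acid-labile epoxides, and the C8 oxygen, which as a free hydroxyl sits 1,3 to the chain epoxide and can close onto C11. The difficulty is that four of six ring carbons carry oxygen in a fixed pattern, the chain centres need their own control, and the esters must arrive after the last carbon–carbon bond formation. The plan rests on one feature: the oxygens on C3 and C6 are cis and 1,4 across ring A, the methyl group sits on C4 between C3 and C5, and the C1 substituent is trans to C6–O. That is the imprint of an oxygen bridge from C3 to C6, that is, of 3-methylfuran 1 after endo addition of an acrylate; the C6–O bond is kept, and the C3–O bond is temporary and is later returned to the same face as the epoxide.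

## Retrosynthetic reasoning

**26 to 25 (C3–O and C4–O of the ring epoxide).** The ring epoxide is removed first. With a free C5 hydroxyl it would be delivered to the wrong face and could migrate by Payne rearrangement; with the C5 ester in place a peracid should attack anti to it. The alkene C3=C4 of 25 serves as a robust placeholder through the whole route. The forward step must pick one alkene out of six and one face.

**25 to 23 and 20 (acyl–O bonds at C5 and C6).** The two ring angelates are cut together, giving diol 23 and angelic anhydride 20. Nothing but the final epoxidation follows this acylation. The forward reaction must esterify two adjacent secondary alcohols, one of them hindered by the other's new ester, without Z to E isomerisation.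

**23 to 22 (two O–Si bonds).** The C5 and C6 oxygens are masked as the same silyl ether, so one buffered fluoride treatment frees both. Silyl ethers survive the Grignard, amide-base and chromium steps that precede.

**22 to 19 and 20 (acyl–O bond at C8).** The C8 angelate is cut on its own, and in the forward direction it is installed directly after C8 is created, while the ring oxygens are still silylated. This costs one step more than a global acylation. In return the route never carries a free C8 hydroxyl next to the chain epoxide through the desilylation, and each acylation step faces a defined set of hydroxyl groups.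

**19 to 14 and 17 (C7–C8).** This cut divides the molecule into a ring half and a chain half at an sp2–sp3 bond next to a carbinol. The C10–C11 epoxide arrives inside aldehyde 17, so the route never holds a second isolated trisubstituted alkene that would compete in the last step. The forward reaction is a chromium/nickel-mediated addition of the alkenyl unit of 14 to 17; it must tolerate the epoxide and set C8 by reagent control.

**17 to 16 to 15 (epoxide C–O bonds, oxidation level).** The C10 centre comes from a reagent-controlled epoxidation of the single alkene of commercial 15. Oxidation of 16 to the aldehyde is left to the last moment because 17 is a β,γ-epoxy aldehyde.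

**14 to 12 to 10 (C7–O of the triflate, C7–CH3).** The carboxyl carbon of the acrylate becomes C7 and the added methyl group becomes the exocyclic methylene. Amide 10 gives methyl ketone 12 by single addition, and kinetic enolisation at the methyl group gives the 1,1-disubstituted enol triflate 14.

**10 to 9 to 8 (C5–H, O–Si).** C5 is set by hydride addition to enone 8. In 8 the C1 and C6 substituents are trans and both equatorial, so axial attack gives the equatorial C5 alcohol, trans to C6–O, as required.

**8 to 7 to 6 to 4 (the C3–O bond of the bridge).** The bridge is opened by β-elimination from a C5 ketone. C4 is the only enolisable α-carbon of 7 (C6 is a bridgehead), so only the C3–O bond can leave; this gives C3=C4 and keeps the oxygen on C6. The ketone comes from exo hydroboration–oxidation of 4 and alcohol oxidation. A direct metal-catalysed SN2′ opening of 4 by an oxygen nucleophile would be shorter, but it is not established for an oxanorbornene with a substituted alkene, and ionisation could equally occur at C6–O to give the methyl-stabilised allyl system.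

**4 to 3 to 1 and 2 (amide exchange; C1–C6 and C2–C3).** Amide 4 comes from the activated ester 3. The cycloaddition of 1 and 2 forms both ring bonds, ring A and the centres C1, C3 and C6 in one catalytic step from two commercial compounds; it needs regio-, endo- and enantiocontrol.

## Alternatives that were turned down

**Alternative 1:** The C8 carbinol carbon is disconnected on both sides (C7–C8 and C9–C10). In the forward step the boron ate complex from ring alkenylboronate A2 and vinyllithium A3 meets 2-methylprop-1-enyl triflate A4 under Pd(OAc)2 and a chiral ferrocene-based bisphosphine. The alkenylpalladium cation activates the vinyl group, the ring alkenyl group migrates from boron to carbon (C7–C8), and reductive elimination joins C9 to C10. This gives boronate A1, which is oxidised with retention to the C8 alcohol.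
- For: C8 is set by the catalyst and two C–C bonds form in one step. On C8 control this is stronger than the chosen route, which depends on a stoichiometric chiral chromium complex.
- Against: the migrating group is a 1,1-disubstituted alkenyl carbon bearing the whole ring, so migration is hindered and direct cross-coupling of A2 with A4 competes. A1 is an allylic boronate and can undergo 1,3-boryl shift toward the methylene terminus. The chain leaves the coupling as a prenyl group, so C10 must be set by epoxidising C10=C11 in a molecule that also holds the ring C3=C4 alkene of the same substitution class. Ring A is not addressed at all; A2 would itself be made from enol triflate 14 by one further step.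
- Comparison: it is an end-game variant, not a ring strategy. It adds a borylation, an oxidation and a second selective epoxidation where the chosen route brings C10 in from 17.

**Alternative 2:** Ring A is cut at C4–C5. In the forward step the (Z)-alkenyl iodide of aldehyde A6 adds to the C5 aldehyde under CrCl2 with catalytic NiCl2, closing the cyclohexene and giving cyclohexenol A5, which is the same compound as 9.
- For: six-membered closure by a mild, chemoselective organochromium addition, with the position of the alkene and of the C4 methyl fixed by the iodide. It has no regiochemical or cycloreversion issue, and on that point it is stronger than the chosen cycloaddition.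
- Against: A6 is an acyclic chain whose C1 and C6 centres need acyclic stereocontrol, whose trisubstituted iodoalkene must be made geometrically pure, and whose α-silyloxy aldehyde is epimerisable at C6 and sits β to an enolisable amide. C5 is formed in the closure under substrate control only, and the cyclic transition state could as well give the cis isomer. Chromium is used stoichiometrically early, on scale.
- Comparison: both routes meet at the same intermediate. The chosen route should reach 9 in six steps from 1 and 2, with the ring and C1/C6 set catalytically and C5 set on a conformationally defined ring. A stereodefined A6 would plausibly need more steps than that before the ring even closes.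

**Alternative 3:** The C3–O and C6–O bonds are cut. In the forward step photosensitised singlet oxygen A9 adds across C3 and C6 of diene A8 to give endoperoxide A7, trans to the C1 substituent.
- For: it uses the same cis-1,4 oxygen relationship, with light and oxygen as reagents and no acid-sensitive furan; on operational simplicity of the key step it is stronger.
- Against: the step forms no C–C bond, so ring A and the C1 centre must already exist in A8, a chiral cyclohexa-1,3-diene prone to 1,5-hydrogen shift and aromatisation. Facial control rests on one substituent a carbon away from the diene terminus. Ene reactions at the C7 methylene unit and at the methyl-bearing diene compete. After reduction the two oxygens are a cis-1,4-diol; the C5 oxygen is still missing and the chain still has to be built from the allylic silyl ether.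
- Comparison: the chosen cycloaddition delivers the same oxygen pattern together with two C–C bonds, the ring and three stereocentres under catalyst control, and leaves the two bridge termini chemically distinct.

Key step: step 1

Assumption 1: the oxazaborolidinium catalyst from (R)-α,α-diphenylprolinol is taken to expose the re face of the α-carbon of bound 2 (giving the 2S adduct 3); if 3 proves to be the antipode, the catalyst from (S)-α,α-diphenylprolinol is used and nothing else changes.

Assumption 2: in step 12 the (R)-configured sulfonamide ligand is taken to give the 8S carbinol; the ligand antipode is used if the sense proves opposite.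

Assumption 3: angelic anhydride 20 is taken as a purchasable reagent; it transfers one angeloyl group per molecule to an alkoxide and the other half leaves as lithium angelate, so it is used in excess in both acylation steps.

## Route

Step 1
Reactants: 1 3-methylfuran; 2 2,2,2-trifluoroethyl acrylate
Product: 3 2,2,2-trifluoroethyl (1S,2S,4S)-5-methyl-7-oxabicyclo[2.2.1]hept-5-ene-2-carboxylate (2-endo ester)
Conditions: (R)-1-(2-methylphenyl)-3,3-diphenyltetrahydro-1H,3H-pyrrolo[1,2-c][1,3,2]oxazaborole·HN(SO2CF3)2 (20 mol %; from (R)-α,α-diphenylprolinol and tri(2-methylphenyl)boroxine, then HN(SO2CF3)2), 1 (2 equiv), CH2Cl2, −78 °C; Et3N quench at −78 °C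
Reagents that add atoms: none
Why: Catalytic asymmetric Diels–Alder reaction; the closest known case is the same oxazaborolidinium-catalysed addition of 2 to furan and simple substituted furans, and 1 is a new diene for it. The boron Lewis acid binds the ester carbonyl of 2 and lowers its LUMO, while the HOMO of 1 is largest at the α-carbon next to the methyl-bearing carbon, so that carbon (C3) forms the more advanced bond to the acrylate CH2 (C2) and the other α-carbon (C6) bonds to the ester-bearing carbon (C1) in a concerted, asynchronous, suprafacial [4+2] addition. Ring A closes by this cycloaddition as the six-membered carbocycle of a 7-oxabicyclo[2.2.1]heptene, with C1–C6 and C2–C3 formed together. C1 is set by the catalyst, whose aryl group covers one face of the bound acrylate so that the diene adds to the re face of the α-carbon. C3 and C6 are set relative to C1 by the endo transition state, which places the ester anti to the oxygen bridge, that is the C1 substituent trans to C6–O. The step needs regioselectivity (methyl and ester 1,4), endo selectivity and enantioselectivity. The first comes from polarisation of 1 by its methyl group, the second from kinetic control at −78 °C with the catalyst destroyed by base before warming (the adduct can equilibrate by cycloreversion), the third from the chiral Lewis acid.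

Step 2
Reactants: 3
Product: 4 (1S,2S,4S)-N-methoxy-N,5-dimethyl-7-oxabicyclo[2.2.1]hept-5-ene-2-carboxamide (2-endo amide)
Conditions: MeNH(OMe)·HCl, i-PrMgCl, THF, −20 °C
Reagents that add atoms: N,O-dimethylhydroxylamine hydrochloride, CNOC.Cl
Why: Weinreb amide formation by aminolysis of the activated trifluoroethyl ester with the chloromagnesium amide; trifluoroethoxide leaves readily at low temperature and the weakly basic reagent should not deprotonate C1, so neither epimerisation nor β-elimination of the bridge is expected. The amide then survives the borane, hydride and base steps that an activated ester would not.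

Step 3
Reactants: 4
Product: 6 (1R,2S,4S,5S,6S)-6-hydroxy-N-methoxy-N,5-dimethyl-7-oxabicyclo[2.2.1]heptane-2-carboxamide (6-exo hydroxyl; 5-endo methyl), via alkylborane 5 (not isolated)
Conditions: BH3·SMe2, THF, 0 °C; then aq. NaOH, 30% H2O2, 0 °C to rt
Reagents that add atoms: hydrogen peroxide, OO
Why: Hydroboration–oxidation; borane adds syn to the strained trisubstituted alkene from the exo face (the endo face is closed by the C1–C2 bridge and the endo amide), with boron on the less substituted C5 and hydrogen on C4, and oxidation with retention gives the exo C5 alcohol. Both new centres are transient (C5 becomes a ketone, C4 becomes sp2); reduction of the amide by borane needs heat and should not compete at 0 °C.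

Step 4
Reactants: 6
Product: 7 (1R,2S,4S,5R)-N-methoxy-N,5-dimethyl-6-oxo-7-oxabicyclo[2.2.1]heptane-2-carboxamide
Conditions: Dess–Martin periodinane, NaHCO3, CH2Cl2, 0 °C to rt
Reagents that add atoms: none
Why: Dess–Martin oxidation of the secondary alcohol under buffered, non-basic conditions, which leaves the enolisable C4–H and the oxygen bridge untouched.

Step 5
Reactants: 7
Product: 8 (1S,2R)-2-[(tert-butyldimethylsilyl)oxy]-N-methoxy-N,4-dimethyl-3-oxocyclohex-4-ene-1-carboxamide
Conditions: TBSOTf (1.2 equiv), Et3N, CH2Cl2, −78 to 0 °C
Reagents that add atoms: tert-butyldimethylsilyl trifluoromethanesulfonate, CC(C)(C)[Si](C)(C)OS(=O)(=O)C(F)(F)F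
Why: Silyl triflate/amine-induced β-elimination of a 7-oxanorbornan-2-one; silylation of the bridge oxygen and removal of the exo C4–H (the only enolisable position, since C6 is a bridgehead) expel the oxygen from C3 with relief of bicyclic strain. The product is the C3=C4 enone with the former bridge oxygen kept on C6 as its silyl ether; connectivity alone decides which C–O bond breaks, and C1 and C6 are untouched.

Step 6
Reactants: 8
Product: 9 (1S,2R,3R)-2-[(tert-butyldimethylsilyl)oxy]-3-hydroxy-N-methoxy-N,4-dimethylcyclohex-4-ene-1-carboxamide
Conditions: NaBH4, CeCl3·7H2O, MeOH, −78 °C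
Reagents that add atoms: none
Why: Luche 1,2-reduction; the trans C1 amide and C6 silyloxy groups hold the half-chair with both equatorial, and the small hydride should add axially to C5, antiperiplanar to the axial C6–H. This gives the equatorial C5 alcohol trans to C6–O; the amide is inert to borohydride.

Step 7
Reactants: 9
Product: 10 (1S,2R,3R)-2,3-bis[(tert-butyldimethylsilyl)oxy]-N-methoxy-N,4-dimethylcyclohex-4-ene-1-carboxamide
Conditions: TBSOTf, 2,6-lutidine, CH2Cl2, −78 to 0 °C
Reagents that add atoms: tert-butyldimethylsilyl trifluoromethanesulfonate, CC(C)(C)[Si](C)(C)OS(=O)(=O)C(F)(F)F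
Why: Silylation of the hindered allylic alcohol with a silyl triflate and a hindered pyridine base; both ring oxygens now carry the same group and can be freed together later.

Step 8
Reactants: 10
Product: 12 1-[(1S,5R,6R)-5,6-bis[(tert-butyldimethylsilyl)oxy]-4-methylcyclohex-3-en-1-yl]ethan-1-one, via magnesium chelate 11 (not isolated)
Conditions: MeMgBr, THF, 0 °C; then pH 7 buffer
Reagents that add atoms: methylmagnesium bromide, C[Mg]Br
Why: Weinreb ketone synthesis; the Grignard reagent adds once to give the stable five-membered chelate 11, which releases the methyl ketone only on work-up, so no tertiary alcohol forms. The trans arrangement at C1 and C6 is the stable one, so C1 is not at risk.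

Step 9
Reactants: 12
Product: 14 1-[(1S,5R,6R)-5,6-bis[(tert-butyldimethylsilyl)oxy]-4-methylcyclohex-3-en-1-yl]ethenyl trifluoromethanesulfonate, via potassium enolate 13 (not isolated)
Conditions: KN(SiMe3)2, THF, −78 °C; then PhN(SO2CF3)2, −78 to 0 °C
Reagents that add atoms: N-phenylbis(trifluoromethanesulfonimide), O=S(=O)(N(c1ccccc1)S(=O)(=O)C(F)(F)F)C(F)(F)F
Why: Kinetic enolisation at the methyl group with a bulky amide base and O-sulfonylation of enolate 13 give the 1,1-disubstituted enol triflate. Deprotonation at the hindered C1 methine, which could expel the C6 silyloxy group, should be much slower at −78 °C.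

Step 10
Reactants: 15 4-methylpent-3-en-1-ol
Product: 16 2-[(2R)-3,3-dimethyloxiran-2-yl]ethan-1-ol
Conditions: 1,2:4,5-di-O-isopropylidene-β-D-erythro-2,3-hexodiulo-2,6-pyranose (30 mol %), KHSO5 (as 2KHSO5·KHSO4·K2SO4), K2CO3, Bu4NHSO4, MeCN–CH2(OMe)2/aq. Na2B4O7–disodium ethylenediaminetetraacetate buffer, 0 °C
Reagents that add atoms: potassium peroxymonosulfate, [K+].[O-]S(=O)(=O)OO
Why: Shi asymmetric epoxidation; the dioxirane from the D-fructose-derived ketone transfers oxygen to the trisubstituted alkene through a spiro transition state, which for this ketone antipode gives R at the CH carbon (C10). The basic buffer protects the epoxy alcohol from acid-catalysed cyclisation.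

Step 11
Reactants: 16
Product: 17 2-[(2R)-3,3-dimethyloxiran-2-yl]acetaldehyde
Conditions: Dess–Martin periodinane, NaHCO3, CH2Cl2, 0 °C; solution of crude 17 used at once
Reagents that add atoms: none
Why: Buffered Dess–Martin oxidation reaches the β,γ-epoxy aldehyde without a base strong enough to trigger β-elimination of the epoxide; the aldehyde is not stored.

Step 12
Reactants: 14; 17
Product: 19 (2S)-3-[(1R,5R,6R)-5,6-bis[(tert-butyldimethylsilyl)oxy]-4-methylcyclohex-3-en-1-yl]-1-[(2R)-3,3-dimethyloxiran-2-yl]but-3-en-2-ol, via alkenylchromium dichloride 18 (not isolated)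
Conditions: CrCl2 (4 equiv), N-{2-[(4R)-4-isopropyl-4,5-dihydro-1,3-oxazol-2-yl]-6-methylphenyl}methanesulfonamide (4.4 equiv), Et3N, THF, rt; then NiCl2 (cat.), 14, 17 (2 equiv), rt
Reagents that add atoms: none
Why: Nozaki–Hiyama–Kishi coupling; zerovalent nickel inserts into the C–OTf bond, the alkenyl group passes to chromium to give 18, and this weakly basic nucleophile adds to the aldehyde without opening the epoxide. C8 is set by reagent control from the chiral sulfonamide–oxazoline ligand on trivalent chromium (the asymmetric variant of the coupling, known for 1,1-disubstituted alkenyl electrophiles); the resident centres C1 and C10 are too remote to decide it.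

Step 13
Reactants: 19; 20 angelic anhydride [(2Z)-2-methylbut-2-enoic anhydride]
Product: 22 (2S)-3-[(1R,5R,6R)-5,6-bis[(tert-butyldimethylsilyl)oxy]-4-methylcyclohex-3-en-1-yl]-1-[(2R)-3,3-dimethyloxiran-2-yl]but-3-en-2-yl (2Z)-2-methylbut-2-enoate, via lithium alkoxide 21 (not isolated)
Conditions: LiN(SiMe3)2 (1.0 equiv), THF, −78 °C; then 20 (1.5 equiv), −78 to −20 °C; pH 7 buffer
Reagents that add atoms: none
Why: O-Acylation of a lithium alkoxide with a carboxylic anhydride; alkoxide 21 takes one angeloyl group from 20 at low temperature, faster than it can attack the chain epoxide, and no nucleophilic catalyst is present, so the Z geometry of the acyl group should be kept. The C8–O bond is not touched, so C8 keeps its configuration, and capping it here removes the hydroxyl that could otherwise close onto C11 of the epoxide during the desilylation.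

Step 14
Reactants: 22
Product: 23 (2S)-3-[(1R,5R,6R)-5,6-dihydroxy-4-methylcyclohex-3-en-1-yl]-1-[(2R)-3,3-dimethyloxiran-2-yl]but-3-en-2-yl (2Z)-2-methylbut-2-enoate
Conditions: Bu4NF, AcOH (1:1), THF, 0 °C to rt
Reagents that add atoms: none
Why: Fluoride-induced cleavage of both silyl ethers; acetic acid keeps the medium near neutral, so no alkoxide attacks the C8 ester or the epoxide, and with C8 esterified no hydroxyl lies within reach of the chain epoxide. No ring epoxide is present yet to rearrange.

Step 15
Reactants: 23; 20
Product: 25 (1R,2R,6R)-6-{(3S)-4-[(2R)-3,3-dimethyloxiran-2-yl]-3-[(2Z)-2-methylbut-2-enoyloxy]but-1-en-2-yl}-3-methylcyclohex-3-ene-1,2-diyl bis[(2Z)-2-methylbut-2-enoate], via dilithium dialkoxide 24 (not isolated)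
Conditions: LiN(SiMe3)2 (2.0 equiv), THF, −78 °C; then 20 (4 equiv), −78 to 0 °C; pH 7 buffer
Reagents that add atoms: none
Why: Double O-acylation of dialkoxide 24 with the anhydride; the two equivalents of amide base are consumed by the hydroxyl groups, which are far more acidic than the γ-hydrogens of the resident angelate, and alkoxide acylation needs neither heat nor a nucleophilic catalyst, so Z to E isomerisation should not occur. C5 and C6 are esterified with retention, and an acyl shift between the three oxygens would be harmless because all three end as the same ester.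

Step 16
Reactants: 25
Product: 26 (1S,2S,3R,4R,6S)-4-{(3S)-4-[(2R)-3,3-dimethyloxiran-2-yl]-3-[(2Z)-2-methylbut-2-enoyloxy]but-1-en-2-yl}-1-methyl-7-oxabicyclo[4.1.0]heptane-2,3-diyl bis[(2Z)-2-methylbut-2-enoate] (the target CNP0258231.1)
Conditions: 3-chloroperbenzoic acid (1.1 equiv), NaHCO3, CH2Cl2, 0 °C
Reagents that add atoms: 3-chloroperbenzoic acid, OOC(=O)c1cccc(Cl)c1
Why: Prilezhaev epoxidation; C3=C4 is the only electron-rich trisubstituted alkene left (the angelate alkenes are conjugated with carbonyl groups, the C7 methylene is less substituted and flanked by an ester), so one equivalent should react there. One face carries the allylic C5 ester and the C1 chain, the other only the homoallylic C6 ester, so attack on the face of the C6 oxygen sets C3 and C4 as required.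

## Compound list

1 | 3-methylfuran | Cc1ccoc1 | starting material
2 | 2,2,2-trifluoroethyl acrylate | C=CC(=O)OCC(F)(F)F | starting material
3 | 2,2,2-trifluoroethyl (1S,2S,4S)-5-methyl-7-oxabicyclo[2.2.1]hept-5-ene-2-carboxylate (2-endo) | FC(F)(F)COC(=O)[C@H]1C[C@H]2C(C)=C[C@@H]1O2 | intermediate
4 | (1S,2S,4S)-N-methoxy-N,5-dimethyl-7-oxabicyclo[2.2.1]hept-5-ene-2-carboxamide (2-endo) | CON(C)C(=O)[C@H]1C[C@H]2C(C)=C[C@@H]1O2 | intermediate
5 | 6-exo-boranyl-N-methoxy-N,5-endo-dimethyl-7-oxabicyclo[2.2.1]heptane-2-endo-carboxamide (monoalkylborane; configuration as in 6) | CON(C)C(=O)[C@H]1C[C@H]2[C@@H](C)[C@H](B)[C@@H]1O2 | intermediate (not isolated)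
6 | (1R,2S,4S,5S,6S)-6-hydroxy-N-methoxy-N,5-dimethyl-7-oxabicyclo[2.2.1]heptane-2-carboxamide | CON(C)C(=O)[C@H]1C[C@H]2[C@@H](C)[C@H](O)[C@@H]1O2 | intermediate
7 | (1R,2S,4S,5R)-N-methoxy-N,5-dimethyl-6-oxo-7-oxabicyclo[2.2.1]heptane-2-carboxamide | CON(C)C(=O)[C@H]1C[C@H]2[C@@H](C)C(=O)[C@@H]1O2 | intermediate
8 | (1S,2R)-2-[(tert-butyldimethylsilyl)oxy]-N-methoxy-N,4-dimethyl-3-oxocyclohex-4-ene-1-carboxamide | CON(C)C(=O)[C@H]1CC=C(C)C(=O)[C@@H]1O[Si](C)(C)C(C)(C)C | intermediate
9 | (1S,2R,3R)-2-[(tert-butyldimethylsilyl)oxy]-3-hydroxy-N-methoxy-N,4-dimethylcyclohex-4-ene-1-carboxamide | CON(C)C(=O)[C@H]1CC=C(C)[C@@H](O)[C@@H]1O[Si](C)(C)C(C)(C)C | intermediate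
10 | (1S,2R,3R)-2,3-bis[(tert-butyldimethylsilyl)oxy]-N-methoxy-N,4-dimethylcyclohex-4-ene-1-carboxamide | CON(C)C(=O)[C@H]1CC=C(C)[C@@H](O[Si](C)(C)C(C)(C)C)[C@@H]1O[Si](C)(C)C(C)(C)C | intermediate
11 | bromomagnesium alkoxide of the tetrahedral methyl adduct of 10 (N,O-chelate) | CON(C)C(C)(O[Mg]Br)[C@H]1CC=C(C)[C@@H](O[Si](C)(C)C(C)(C)C)[C@@H]1O[Si](C)(C)C(C)(C)C | intermediate (not isolated)
12 | 1-[(1S,5R,6R)-5,6-bis[(tert-butyldimethylsilyl)oxy]-4-methylcyclohex-3-en-1-yl]ethan-1-one | CC(=O)[C@H]1CC=C(C)[C@@H](O[Si](C)(C)C(C)(C)C)[C@@H]1O[Si](C)(C)C(C)(C)C | intermediate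
13 | potassium enolate of 12 (terminal, at the methyl group) | C=C([O-])[C@H]1CC=C(C)[C@@H](O[Si](C)(C)C(C)(C)C)[C@@H]1O[Si](C)(C)C(C)(C)C.[K+] | intermediate (not isolated)
14 | 1-[(1S,5R,6R)-5,6-bis[(tert-butyldimethylsilyl)oxy]-4-methylcyclohex-3-en-1-yl]ethenyl trifluoromethanesulfonate | C=C(OS(=O)(=O)C(F)(F)F)[C@H]1CC=C(C)[C@@H](O[Si](C)(C)C(C)(C)C)[C@@H]1O[Si](C)(C)C(C)(C)C | intermediate
15 | 4-methylpent-3-en-1-ol | CC(C)=CCCO | starting material
16 | 2-[(2R)-3,3-dimethyloxiran-2-yl]ethan-1-ol | OCC[C@H]1OC1(C)C | intermediate
17 | 2-[(2R)-3,3-dimethyloxiran-2-yl]acetaldehyde | O=CC[C@H]1OC1(C)C | intermediate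
18 | alkenylchromium dichloride from 14 (ligand omitted) | C=C([Cr](Cl)Cl)[C@H]1CC=C(C)[C@@H](O[Si](C)(C)C(C)(C)C)[C@@H]1O[Si](C)(C)C(C)(C)C | intermediate (not isolated)
19 | (2S)-3-[(1R,5R,6R)-5,6-bis[(tert-butyldimethylsilyl)oxy]-4-methylcyclohex-3-en-1-yl]-1-[(2R)-3,3-dimethyloxiran-2-yl]but-3-en-2-ol | C=C([C@H](C[C@H]1OC1(C)C)O)[C@H]1CC=C(C)[C@@H](O[Si](C)(C)C(C)(C)C)[C@@H]1O[Si](C)(C)C(C)(C)C | intermediate
20 | angelic anhydride, (2Z)-2-methylbut-2-enoic anhydride | C/C=C(/C)C(=O)OC(=O)/C(C)=C\C | starting material
21 | lithium alkoxide of 19 (at C8) | C=C([C@H](C[C@H]1OC1(C)C)[O-])[C@H]1CC=C(C)[C@@H](O[Si](C)(C)C(C)(C)C)[C@@H]1O[Si](C)(C)C(C)(C)C.[Li+] | intermediate (not isolated)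
22 | (2S)-3-[(1R,5R,6R)-5,6-bis[(tert-butyldimethylsilyl)oxy]-4-methylcyclohex-3-en-1-yl]-1-[(2R)-3,3-dimethyloxiran-2-yl]but-3-en-2-yl (2Z)-2-methylbut-2-enoate | C=C([C@H](C[C@H]1OC1(C)C)OC(=O)/C(C)=C\C)[C@H]1CC=C(C)[C@@H](O[Si](C)(C)C(C)(C)C)[C@@H]1O[Si](C)(C)C(C)(C)C | intermediate
23 | (2S)-3-[(1R,5R,6R)-5,6-dihydroxy-4-methylcyclohex-3-en-1-yl]-1-[(2R)-3,3-dimethyloxiran-2-yl]but-3-en-2-yl (2Z)-2-methylbut-2-enoate | C=C([C@H](C[C@H]1OC1(C)C)OC(=O)/C(C)=C\C)[C@H]1CC=C(C)[C@@H](O)[C@@H]1O | intermediate
24 | dilithium dialkoxide of 23 (at C5 and C6) | C=C([C@H](C[C@H]1OC1(C)C)OC(=O)/C(C)=C\C)[C@H]1CC=C(C)[C@@H]([O-])[C@@H]1[O-].[Li+].[Li+] | intermediate (not isolated)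
25 | tri-angelate with ring alkene, (1R,2R,6R)-6-{(3S)-4-[(2R)-3,3-dimethyloxiran-2-yl]-3-[(2Z)-2-methylbut-2-enoyloxy]but-1-en-2-yl}-3-methylcyclohex-3-ene-1,2-diyl bis[(2Z)-2-methylbut-2-enoate] | C=C([C@H](C[C@H]1OC1(C)C)OC(=O)/C(C)=C\C)[C@H]1CC=C(C)[C@@H](OC(=O)/C(C)=C\C)[C@@H]1OC(=O)/C(C)=C\C | intermediate
26 | CNP0258231.1, (1S,2S,3R,4R,6S)-4-{(3S)-4-[(2R)-3,3-dimethyloxiran-2-yl]-3-[(2Z)-2-methylbut-2-enoyloxy]but-1-en-2-yl}-1-methyl-7-oxabicyclo[4.1.0]heptane-2,3-diyl bis[(2Z)-2-methylbut-2-enoate] | C=C([C@H](C[C@H]1OC1(C)C)OC(=O)/C(C)=C\C)[C@H]1C[C@@H]2O[C@]2(C)[C@@H](OC(=O)/C(C)=C\C)[C@@H]1OC(=O)/C(C)=C\C | target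

## Step count and least certain steps

Total: 16 steps. Longest linear sequence: 14 steps (steps 1–9, then 12–16); the chain fragment takes 2 steps (10 and 11).

**Step 1 (key step).** The electron-rich furan 1 may add to activated 2 by conjugate (Friedel–Crafts-type) attack at its free α-position, or oligomerise under the strongly acidic catalyst, instead of cycloadding. Endo and regiochemical purity may erode by cycloreversion and re-addition if the catalyst survives warming, and face selectivity may be lower than with unsubstituted furan. The fallback changes the dienophile and the mode of activation to two-point binding. Starting from 1, N-acryloyl-1,3-oxazolidin-2-one is added at −78 °C under the cationic divalent copper complex [Cu(t-Bu-box)](SbF6)2 (t-Bu-box = 2,2′-(propane-2,2-diyl)bis(4-tert-butyl-4,5-dihydro-1,3-oxazole), ligand antipode chosen for the 1S,2S,4S adduct), which should give the endo imide 3-[(1S,2S,4S)-5-methyl-7-oxabicyclo[2.2.1]hept-5-ene-2-carbonyl]-1,3-oxazolidin-2-one F1. Exchange of the oxazolidinone for the N-methoxy-N-methylamide with MeNH(OMe)·HCl and AlMe3 returns the route to 4.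

**Step 12.** The chiral chromium complex may not override the small intrinsic bias, giving poor selectivity at C8. Aldehyde 17 may also be lost by β-elimination (epoxide opening to the γ-hydroxy enal) under the Lewis-acidic, amine-containing conditions. The fallback replaces reagent control by inversion. Starting from 14 and 17, the coupling is run without ligand (CrCl2, catalytic NiCl2, DMF) and the C8 epimers are separated; the unwanted (2R)-epimer of 19 F2 is converted by Mitsunobu reaction (4-nitrobenzoic acid, PPh3, diisopropyl azodicarboxylate) into the inverted 4-nitrobenzoate of 19 F3, and methanolysis (K2CO3, MeOH) returns the route to 19.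

**Step 16.** Facial selectivity may be poor because all ring substituents are equatorial and the allylic ester is only a modest steric director; some peracid may also be consumed at the C7 methylene.

**Step 15.** The second acylation, at the hydroxyl flanked by the first new ester, may stall. Locally concentrated amide base may also deprotonate the resident C8 angelate at its γ-position, which would scramble or deconjugate that alkene. The fallback builds the two ring Z alkenes after the ester bonds. Starting from 23, esterification at room temperature with 2-[bis(2,2,2-trifluoroethoxy)phosphoryl]propanoic acid (N,N′-dicyclohexylcarbodiimide, 4-dimethylaminopyridine) gives the bis{2-[bis(2,2,2-trifluoroethoxy)phosphoryl]propanoate} of 23 F4. Twofold Z-selective Still–Gennari olefination with acetaldehyde (KN(SiMe3)2, 18-crown-6, THF, −78 °C) returns the route to 25.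

**Step 6.** Hydride may add to the wrong face if the polar α-silyloxy group or the C4 methyl group perturbs the axial preference, giving the cis arrangement at C5 and C6. The fallback uses intramolecular delivery. Starting from 7, DBU opens the bridge to the free hydroxy enone (1S,2R)-2-hydroxy-N-methoxy-N,4-dimethyl-3-oxocyclohex-4-ene-1-carboxamide F5. Me4NBH(OAc)3 in AcOH/MeCN, bound to the C6 hydroxyl, delivers hydride to C5 on the face of that hydroxyl and gives the trans diol (1S,2R,3R)-2,3-dihydroxy-N-methoxy-N,4-dimethylcyclohex-4-ene-1-carboxamide F6. Double silylation (TBSOTf, 2,6-lutidine) returns the route to 10.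

## Further compounds

F1 | step 1 | 3-[(1S,2S,4S)-5-methyl-7-oxabicyclo[2.2.1]hept-5-ene-2-carbonyl]-1,3-oxazolidin-2-one | O=C1OCCN1C(=O)[C@H]1C[C@H]2C(C)=C[C@@H]1O2
F2 | step 12 | (2R)-epimer of 19, (2R)-3-[(1R,5R,6R)-5,6-bis[(tert-butyldimethylsilyl)oxy]-4-methylcyclohex-3-en-1-yl]-1-[(2R)-3,3-dimethyloxiran-2-yl]but-3-en-2-ol | C=C([C@@H](C[C@H]1OC1(C)C)O)[C@H]1CC=C(C)[C@@H](O[Si](C)(C)C(C)(C)C)[C@@H]1O[Si](C)(C)C(C)(C)C
F3 | step 12 | 4-nitrobenzoate of 19 (2S) | C=C([C@H](C[C@H]1OC1(C)C)OC(=O)c1ccc(cc1)[N+](=O)[O-])[C@H]1CC=C(C)[C@@H](O[Si](C)(C)C(C)(C)C)[C@@H]1O[Si](C)(C)C(C)(C)C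
F4 | step 15 | bis{2-[bis(2,2,2-trifluoroethoxy)phosphoryl]propanoate} of 23 (at C5 and C6; C8 angelate kept) | C=C([C@H](C[C@H]1OC1(C)C)OC(=O)/C(C)=C\C)[C@H]1CC=C(C)[C@@H](OC(=O)C(C)P(=O)(OCC(F)(F)F)OCC(F)(F)F)[C@@H]1OC(=O)C(C)P(=O)(OCC(F)(F)F)OCC(F)(F)F
F5 | step 6 | (1S,2R)-2-hydroxy-N-methoxy-N,4-dimethyl-3-oxocyclohex-4-ene-1-carboxamide | CON(C)C(=O)[C@H]1CC=C(C)C(=O)[C@@H]1O
F6 | step 6 | (1S,2R,3R)-2,3-dihydroxy-N-methoxy-N,4-dimethylcyclohex-4-ene-1-carboxamide | CON(C)C(=O)[C@H]1CC=C(C)[C@@H](O)[C@@H]1O
A1 | alternative 1 | C8 allylic pinacol boronate with prenyl group | C=C([C@H](CC=C(C)C)B1OC(C)(C)C(C)(C)O1)[C@H]2CC=C(C)[C@@H](O[Si](C)(C)C(C)(C)C)[C@@H]2O[Si](C)(C)C(C)(C)C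
A2 | alternative 1 | ring alkenylboronate (pinacol ester at C7) | C=C(B1OC(C)(C)C(C)(C)O1)[C@H]1CC=C(C)[C@@H](O[Si](C)(C)C(C)(C)C)[C@@H]1O[Si](C)(C)C(C)(C)C
A3 | alternative 1 | vinyllithium | [Li]C=C
A4 | alternative 1 | 2-methylprop-1-enyl trifluoromethanesulfonate | CC(C)=COS(=O)(=O)C(F)(F)F
A5 | alternative 2 | cyclohexenol with C5–OH, C6 silyl ether and C7 Weinreb amide (identical with 9) | CON(C)C(=O)[C@H]1CC=C(C)[C@@H](O)[C@@H]1O[Si](C)(C)C(C)(C)C
A6 | alternative 2 | (2S,3R,Z)-3-[(tert-butyldimethylsilyl)oxy]-2-(3-iodobut-2-en-1-yl)-N-methoxy-N-methyl-4-oxobutanamide | CON(C)C(=O)[C@@H](C/C=C(/C)I)[C@@H](O[Si](C)(C)C(C)(C)C)C=O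
A7 | alternative 3 | endoperoxide bridging C3 and C6, trans to the C1 substituent | C=C(CO[Si](C)(C)C(C)(C)C)[C@H]1C[C@H]2C(C)=C[C@@H]1OO2
A8 | alternative 3 | (5S)-5-{3-[(tert-butyldimethylsilyl)oxy]prop-1-en-2-yl}-2-methylcyclohexa-1,3-diene | C=C(CO[Si](C)(C)C(C)(C)C)[C@H]1CC=C(C)C=C1
A9 | alternative 3 | dioxygen (used in its singlet state) | O=O
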